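## Retrosynthetic overview

1. The flavanone is attached last: Mitsunobu inversion joins the 7-OH of (S)-pinocembrin to an (R)-benzylic alcohol, which comes from chelation-controlled reduction of a 5-exo-benzoyl lactone. The benzoyl group is placed on C5 from the convex face by decarboxylative acylation of a lactone 5-carboxylic acid.
2. That acid carbon and the lactone arm C3–C2 are the two ends of the three-carbon bridge of an 8-oxabicyclo[3.2.1]oct-3-en-2-one, cut between the former ketone carbon and its α-carbon (silyl enol ether, ozonolysis). Lactonization onto the 6-endo oxygen then gives the furo[3,2-b]furanone.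
3. The oxabicycle is made in one step by dearomative [5+2] cycloaddition of aromatic 3-oxidopyrylium (from furfuryl alcohol) with a chiral vinyl ether. This forms C5–C6 and C6a–C3a of the furofuranone together and sets C3a and C6a.
4. Enabling feature: ring O4 with its two CH neighbours C3a and C5 is a carbonyl-ylide unit, and C3a–C3–C2 plus the single carbon on C5 complete a six-membered 3-oxidopyrylium. C6–C6a–O1 is a vinyl ether, and the cis C6a–O1/C3a–C3 relation of the lactone is the endo mode of that cycloaddition.
5. Ring order: pyranone (step 1), tetrahydrofuran inside the oxabicycle (step 4), carbocyclic bridge opened (step 6), γ-lactone (step 8), flavanone appended (step 11).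

Key step: step 4

Assumption: the (R)-1-(2,4,6-triisopropylphenyl)ethyl group is taken to direct the ylide to the vinyl ether face that gives the (6R) adduct (s-trans enol ether, carbinol C–H in the enol ether plane, attack anti to the aryl ring); if the opposite sense were met, the (S)-alcohol would replace 4 and nothing else would change.

## Route

Step 1
Reactants: 1 furfuryl alcohol
Product: 2 6-hydroxy-2H-pyran-3(6H)-one (racemic hemiacetal)
Conditions: mCPBA (1.1 equiv), CH2Cl2, 0 → 23 °C
Reagents that add atoms: 3-chloroperoxybenzoic acid, O=C(OO)c1cccc(Cl)c1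
Why: Achmatowicz rearrangement: peracid oxidation of the furan at its 2,5-positions gives a (Z)-enedione that recloses through the CH2OH oxygen to the pyranone hemiacetal, whose new acetal center is racemic and is erased in step 4.

Step 2
Reactants: 2 6-hydroxy-2H-pyran-3(6H)-one
Product: 3 6-acetoxy-2H-pyran-3(6H)-one (racemic)
Conditions: Ac2O, pyridine, DMAP (cat.), CH2Cl2, 0 °C
Reagents that add atoms: acetic anhydride, CC(=O)OC(C)=O
Why: O-acetylation of the hemiacetal (nucleophilic acyl substitution) installs the leaving group needed for pyrylium formation; the acetal center stays racemic and is of no consequence.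

Step 3
Reactants: 4 (R)-1-(2,4,6-triisopropylphenyl)ethanol; 5 vinyl acetate
Product: 6 (R)-1,3,5-triisopropyl-2-[1-(vinyloxy)ethyl]benzene
Conditions: [Ir(cod)Cl]2 (1 mol%), Na2CO3 (0.6 equiv), toluene, 100 °C
Reagents that add atoms: none
Why: Iridium-catalysed transfer vinylation from vinyl acetate exchanges O–H for O–vinyl without touching the C–O bond of the carbinol, so the (R) center is retained.

Step 4
Reactants: 3 6-acetoxy-2H-pyran-3(6H)-one (2 equiv); 6 (R)-1,3,5-triisopropyl-2-[1-(vinyloxy)ethyl]benzene
Product: 8 (1R,5R,6R)-6-[(R)-1-(2,4,6-triisopropylphenyl)ethoxy]-8-oxabicyclo[3.2.1]oct-3-en-2-one, via 3-oxidopyrylium 7 (not isolated)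
Conditions: Et3N (slow addition), CH2Cl2, 23 → 40 °C
Reagents that add atoms: none
Why: Et3N expels acetate from 3 to give the aromatic betaine 7, whose C2 and C6 (the two carbons flanking the ring oxygen, a carbonyl-ylide unit) add suprafacially to the electron-rich alkene of 6 in a concerted dearomative [5+2] cycloaddition that forms C1–C7 and C5–C6 of 8 together. The closest known reaction is the cycloaddition of 3-oxidopyrylium, generated in the same way from 6-acetoxy-2H-pyran-3(6H)-one, with simple alkyl vinyl ethers. Both new rings, the tetrahydrofuran (C1–O8–C5–C6–C7) and the cycloheptenone (C1 to C7), are closed in the cycloaddition mode, each by the same pair of C–C bonds. C1 and C5 are held cis by the bridge, and C6 should be endo (alkoxy syn to the enone bridge), the usual outcome for vinyl ethers, which is the cis relation between the future lactone oxygen and the CH2–C(=O) arm. The absolute sense comes from the auxiliary: in the s-trans vinyl ether with the carbinol C–H in the plane, the triisopropylphenyl group should cover one face, so the ylide attacks the other and gives (6R) and with it (1R,5R); the minor diastereomer is removed by chromatography. The step needs 6-alkoxy regiochemistry, which follows because both frontier orbitals of 7 have their larger coefficient at C2 and this carbon bonds to the CH2 terminus of the vinyl ether, and it needs cycloaddition to outrun dimerization of 7, which is secured by adding the base slowly to excess 3 in the presence of 6.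

Step 5
Reactants: 8 (1R,5R,6R)-6-[(R)-1-(2,4,6-triisopropylphenyl)ethoxy]-8-oxabicyclo[3.2.1]oct-3-en-2-one
Product: 10 (1R,5R,6R)-6-[(R)-1-(2,4,6-triisopropylphenyl)ethoxy]-2-(triethylsilyloxy)-8-oxabicyclo[3.2.1]oct-2-ene, via lithium enolate 9 (not isolated)
Conditions: LiBH(s-Bu)3 (L-Selectride), THF, −78 °C; then Et3SiCl, Et3N, −78 → 0 °C
Reagents that add atoms: chlorotriethylsilane, CC[Si](Cl)(CC)CC
Why: Conjugate (1,4) hydride reduction of the β-unsubstituted enone by the hindered trialkylborohydride followed by O-silylation of the enolate, the bridgehead C1 being unable to enolize so that only the C2=C3 enol ether can form; no stereocenter is created or touched.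

Step 6
Reactants: 10 (1R,5R,6R)-6-[(R)-1-(2,4,6-triisopropylphenyl)ethoxy]-2-(triethylsilyloxy)-8-oxabicyclo[3.2.1]oct-2-ene
Product: 12 (2R,4R,5R)-5-(2-oxoethyl)-4-[(R)-1-(2,4,6-triisopropylphenyl)ethoxy]tetrahydrofuran-2-carboxylic acid, via silyl ester aldehyde 11 (not isolated)
Conditions: O3, pyridine (3 equiv), CH2Cl2, −78 °C; then aqueous NaH2PO4 work-up
Reagents that add atoms: ozone, [O-][O+]=O
Why: Ozonolysis of the electron-rich silyl enol ether cleaves C2=C3 chemoselectively (pyridine decomposes the carbonyl oxide without a reductive work-up), C2 becoming the silyl ester and then the acid on hydrolysis and C3 the aldehyde, with all three ring stereocenters untouched.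

Step 7
Reactants: 12 (2R,4R,5R)-5-(2-oxoethyl)-4-[(R)-1-(2,4,6-triisopropylphenyl)ethoxy]tetrahydrofuran-2-carboxylic acid
Product: 13 (2R,4R,5R)-5-(carboxymethyl)-4-[(R)-1-(2,4,6-triisopropylphenyl)ethoxy]tetrahydrofuran-2-carboxylic acid
Conditions: NaClO2, NaH2PO4, 2-methyl-2-butene, t-BuOH/H2O, 0 → 23 °C
Reagents that add atoms: sodium chlorite, [Na+].[O-]Cl=O
Why: Pinnick oxidation converts the aldehyde into the acid under buffered, weakly acidic conditions that avoid β-elimination of the ring oxygen and leave the stereocenters intact.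

Step 8
Reactants: 13 (2R,4R,5R)-5-(carboxymethyl)-4-[(R)-1-(2,4,6-triisopropylphenyl)ethoxy]tetrahydrofuran-2-carboxylic acid
Product: 15 (3aR,5R,6aR)-2-oxohexahydrofuro[3,2-b]furan-5-carboxylic acid, via hydroxy diacid 14 (not isolated)
Conditions: CF3CO2H, CH2Cl2, 0 → 23 °C
Reagents that add atoms: none
Why: Acidolysis of the hindered secondary benzylic ether (ionization at the benzylic carbon, so the ring C–O bond and its configuration are retained) frees the 4-hydroxyl, which is cis to the CH2CO2H arm and closes to the unstrained cis-fused γ-lactone (acid-catalysed lactonization), the 2-carboxyl group staying free.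

Step 9
Reactants: 15 (3aR,5R,6aR)-2-oxohexahydrofuro[3,2-b]furan-5-carboxylic acid; 16 benzoyl chloride
Product: 18 (3aR,5S,6aR)-5-benzoyltetrahydrofuro[3,2-b]furan-2(3H)-one, via mixed anhydride 17 (not isolated)
Conditions: Ir[dF(CF3)ppy]2(dtbbpy)PF6 (1 mol%), NiCl2·glyme (10 mol%), 4,4'-di-tert-butyl-2,2'-bipyridine (10 mol%), DBU (1.0 equiv), 1,4-dioxane, blue LEDs, 23 °C
Reagents that add atoms: none
Why: Nickel/photoredox decarboxylative acylation: the mixed anhydride formed in the flask adds to zerovalent nickel at the aroyl side, the iridium photocatalyst oxidizes the α-oxy carboxylate to the C5 radical with loss of CO2, and the nickel acyl should capture this planar radical on the convex face, anti to the cis-fused lactone, so that reductive elimination gives the exo (5S) ketone, which is also expected to be the more stable C5 epimer.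

Step 10
Reactants: 18 (3aR,5S,6aR)-5-benzoyltetrahydrofuro[3,2-b]furan-2(3H)-one
Product: 19 (3aR,5S,6aR)-5-[(R)-hydroxy(phenyl)methyl]tetrahydrofuro[3,2-b]furan-2(3H)-one
Conditions: Zn(BH4)2, Et2O, −40 → 0 °C; then aqueous NH4Cl
Reagents that add atoms: none
Why: Chelation-controlled ketone reduction: zinc bridges the carbonyl oxygen and ring O4 and hydride enters from the face of the chelate anti to C6, which should give the (R)-carbinol (anti to O4), while the lactone is inert to Zn(BH4)2 at low temperature.

Step 11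
Reactants: 19 (3aR,5S,6aR)-5-[(R)-hydroxy(phenyl)methyl]tetrahydrofuro[3,2-b]furan-2(3H)-one; 20 (S)-pinocembrin
Product: 21 (3aR,5S,6aR)-5-[(S)-{[(2S)-5-hydroxy-4-oxo-2-phenylchroman-7-yl]oxy}(phenyl)methyl]tetrahydrofuro[3,2-b]furan-2(3H)-one
Conditions: PPh3, DIAD, THF, 0 → 23 °C
Reagents that add atoms: none
Why: Mitsunobu etherification: the more acidic 7-OH of the flavanone (para to the carbonyl; the 5-OH is hydrogen-bonded to it) displaces the activated benzylic oxygen by SN2 with inversion, (R) to (S), under neutral conditions that spare the lactone and the base-sensitive flavanone C2 center.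

## Compound list

1 | furfuryl alcohol | OCc1ccco1 | starting material
2 | 6-hydroxy-2H-pyran-3(6H)-one (racemic) | O=C1COC(O)C=C1 | intermediate
3 | 6-acetoxy-2H-pyran-3(6H)-one (racemic) | CC(=O)OC1OCC(=O)C=C1 | intermediate
4 | (R)-1-(2,4,6-triisopropylphenyl)ethanol | O[C@H](C)c1c(C(C)C)cc(C(C)C)cc1C(C)C | starting material
5 | vinyl acetate | CC(=O)OC=C | starting material
6 | (R)-1,3,5-triisopropyl-2-[1-(vinyloxy)ethyl]benzene | C=CO[C@H](C)c1c(C(C)C)cc(C(C)C)cc1C(C)C | intermediate
7 | 3-oxidopyrylium (pyrylium-3-olate, formed in the flask) | [O-]c1ccc[o+]c1 | intermediate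
8 | (1R,5R,6R)-6-[(R)-1-(2,4,6-triisopropylphenyl)ethoxy]-8-oxabicyclo[3.2.1]oct-3-en-2-one (6-endo ether) | O=C1C=C[C@@H]2[C@H](O[C@H](C)c3c(C(C)C)cc(C(C)C)cc3C(C)C)C[C@H]1O2 | intermediate
9 | lithium (1R,5R,6R)-6-[(R)-1-(2,4,6-triisopropylphenyl)ethoxy]-8-oxabicyclo[3.2.1]oct-2-en-2-olate (formed in the flask) | [Li+].[O-]C1=CC[C@@H]2[C@H](O[C@H](C)c3c(C(C)C)cc(C(C)C)cc3C(C)C)C[C@H]1O2 | intermediate
10 | (1R,5R,6R)-6-[(R)-1-(2,4,6-triisopropylphenyl)ethoxy]-2-(triethylsilyloxy)-8-oxabicyclo[3.2.1]oct-2-ene | CC[Si](CC)(CC)OC1=CC[C@@H]2[C@H](O[C@H](C)c3c(C(C)C)cc(C(C)C)cc3C(C)C)C[C@H]1O2 | intermediate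
11 | triethylsilyl (2R,4R,5R)-5-(2-oxoethyl)-4-[(R)-1-(2,4,6-triisopropylphenyl)ethoxy]tetrahydrofuran-2-carboxylate (formed in the flask) | O=CC[C@H]1O[C@@H](C(=O)O[Si](CC)(CC)CC)C[C@H]1O[C@H](C)c2c(C(C)C)cc(C(C)C)cc2C(C)C | intermediate
12 | (2R,4R,5R)-5-(2-oxoethyl)-4-[(R)-1-(2,4,6-triisopropylphenyl)ethoxy]tetrahydrofuran-2-carboxylic acid (all-cis) | O=CC[C@H]1O[C@@H](C(=O)O)C[C@H]1O[C@H](C)c2c(C(C)C)cc(C(C)C)cc2C(C)C | intermediate
13 | (2R,4R,5R)-5-(carboxymethyl)-4-[(R)-1-(2,4,6-triisopropylphenyl)ethoxy]tetrahydrofuran-2-carboxylic acid | OC(=O)C[C@H]1O[C@@H](C(=O)O)C[C@H]1O[C@H](C)c2c(C(C)C)cc(C(C)C)cc2C(C)C | intermediate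
14 | (2R,4R,5R)-5-(carboxymethyl)-4-hydroxytetrahydrofuran-2-carboxylic acid (formed in the flask) | OC(=O)C[C@H]1O[C@@H](C(=O)O)C[C@H]1O | intermediate
15 | (3aR,5R,6aR)-2-oxohexahydrofuro[3,2-b]furan-5-carboxylic acid | O=C1C[C@H]2O[C@@H](C(=O)O)C[C@H]2O1 | intermediate
16 | benzoyl chloride | O=C(Cl)c1ccccc1 | starting material
17 | benzoic (3aR,5R,6aR)-2-oxohexahydrofuro[3,2-b]furan-5-carboxylic anhydride (formed in the flask) | O=C1C[C@H]2O[C@@H](C(=O)OC(=O)c3ccccc3)C[C@H]2O1 | intermediate
18 | (3aR,5S,6aR)-5-benzoyltetrahydrofuro[3,2-b]furan-2(3H)-one (5-exo) | O=C1C[C@H]2O[C@H](C(=O)c3ccccc3)C[C@H]2O1 | intermediate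
19 | (3aR,5S,6aR)-5-[(R)-hydroxy(phenyl)methyl]tetrahydrofuro[3,2-b]furan-2(3H)-one | O=C1C[C@H]2O[C@H]([C@H](O)c3ccccc3)C[C@H]2O1 | intermediate
20 | (S)-pinocembrin, (2S)-5,7-dihydroxy-2-phenylchroman-4-one | Oc1cc(O)c2c(c1)O[C@H](c1ccccc1)CC2=O | starting material
21 | (3aR,5S,6aR)-5-[(S)-{[(2S)-5-hydroxy-4-oxo-2-phenylchroman-7-yl]oxy}(phenyl)methyl]tetrahydrofuro[3,2-b]furan-2(3H)-one | O=C1C[C@H]2O[C@H]([C@@H](Oc3cc(O)c4c(c3)O[C@H](c3ccccc3)CC4=O)c3ccccc3)C[C@H]2O1 | target

## Step count and risks

Total step count: 11. Longest linear sequence: 10 steps (steps 1, 2 and 4 to 11 from furfuryl alcohol; step 3 is a one-step side branch).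

Steps most likely to fail:

Step 4. The hindered vinyl ether may add too slowly to compete with dimerization of the ylide, the bulky alkoxy group may erode the endo preference, or the remote auxiliary may discriminate the two faces of the alkene poorly. The fallback sets out from 3 and comes back at 19; it gives up auxiliary control for a late catalyst-controlled resolution. Acetate 3 is combined with commercial tert-butyl vinyl ether (Et3N, CH2Cl2) to give racemic 6-endo-tert-butoxy-8-oxabicyclo[3.2.1]oct-3-en-2-one F1. The chemistry of steps 5 to 9 is then run on the racemate: conjugate reduction to the racemic lithium enolate F2 and silylation to the racemic triethylsilyl enol ether F3, ozonolysis through the racemic silyl ester aldehyde F4 to the racemic aldehyde acid F5, chlorite oxidation to the racemic diacid F6, acidolysis of the tert-butyl ether through the racemic hydroxy diacid F7 to the racemic lactone acid F8, and decarboxylative benzoylation through the racemic mixed anhydride F9 to the racemic 5-exo-benzoyl lactone F10. Asymmetric transfer hydrogenation of F10 with RuCl[(S,S)-TsDPEN](p-cymene) in HCO2H/Et3N should then set the (R)-carbinol in both enantiomers of the ketone under catalyst control, so that one enantiomer gives 19 and the other the diastereomeric alcohol F11; the two are separated by chromatography and 19 goes on to step 11.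

Step 9. Capture of the C5 radical by nickel may be inefficient (reduction or dimerization of the radical), it may occur on both faces of the bicycle, and free base may open the β-alkoxy lactone. The fallback sets out from 15 and comes back at 18; it forms the C–C bond by a polar acylation with retention and corrects C5 afterwards. Acid 15 is converted with (COCl)2 and catalytic DMF into (3aR,5R,6aR)-2-oxohexahydrofuro[3,2-b]furan-5-carbonyl chloride F12, which is coupled with PhZnCl under Pd(PPh3)4 (Negishi acylation) to the 5-endo-benzoyl lactone F13. Equilibration of F13 with catalytic DBU in toluene through the ketone enolate should favour the exo ketone 18; the two epimers are separated and recovered F13 is equilibrated again.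

Step 11. Displacement at the hindered, oxygen-flanked benzylic carbinol may be slow, so that ionization with loss of configuration or attack by the hydrazide anion competes. The fallback sets out from 19 and comes back at 21; it separates activation from displacement. Alcohol 19 is converted with MsCl and Et3N in CH2Cl2 at −20 °C into the (R)-methanesulfonate F14, which is displaced with inversion by the 7-phenoxide of 20 (Cs2CO3, DMF, 0 → 23 °C) to give 21.

## Further compounds

F1 | step 4 | rac-(1R,5R,6R)-6-tert-butoxy-8-oxabicyclo[3.2.1]oct-3-en-2-one | O=C1C=C[C@@H]2[C@H](OC(C)(C)C)C[C@H]1O2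
F2 | step 4 | rac-lithium (1R,5R,6R)-6-tert-butoxy-8-oxabicyclo[3.2.1]oct-2-en-2-olate (formed in the flask) | [Li+].[O-]C1=CC[C@@H]2[C@H](OC(C)(C)C)C[C@H]1O2
F3 | step 4 | rac-(1R,5R,6R)-6-tert-butoxy-2-(triethylsilyloxy)-8-oxabicyclo[3.2.1]oct-2-ene | CC[Si](CC)(CC)OC1=CC[C@@H]2[C@H](OC(C)(C)C)C[C@H]1O2
F4 | step 4 | rac-triethylsilyl (2R,4R,5R)-4-tert-butoxy-5-(2-oxoethyl)tetrahydrofuran-2-carboxylate (formed in the flask) | O=CC[C@H]1O[C@@H](C(=O)O[Si](CC)(CC)CC)C[C@H]1OC(C)(C)C
F5 | step 4 | rac-(2R,4R,5R)-4-tert-butoxy-5-(2-oxoethyl)tetrahydrofuran-2-carboxylic acid | O=CC[C@H]1O[C@@H](C(=O)O)C[C@H]1OC(C)(C)C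
F6 | step 4 | rac-(2R,4R,5R)-4-tert-butoxy-5-(carboxymethyl)tetrahydrofuran-2-carboxylic acid | OC(=O)C[C@H]1O[C@@H](C(=O)O)C[C@H]1OC(C)(C)C
F7 | step 4 | rac-(2R,4R,5R)-5-(carboxymethyl)-4-hydroxytetrahydrofuran-2-carboxylic acid (formed in the flask) | OC(=O)C[C@H]1O[C@@H](C(=O)O)C[C@H]1O
F8 | step 4 | rac-(3aR,5R,6aR)-2-oxohexahydrofuro[3,2-b]furan-5-carboxylic acid | O=C1C[C@H]2O[C@@H](C(=O)O)C[C@H]2O1
F9 | step 4 | rac-benzoic (3aR,5R,6aR)-2-oxohexahydrofuro[3,2-b]furan-5-carboxylic anhydride (formed in the flask) | O=C1C[C@H]2O[C@@H](C(=O)OC(=O)c3ccccc3)C[C@H]2O1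
F10 | step 4 | rac-(3aR,5S,6aR)-5-benzoyltetrahydrofuro[3,2-b]furan-2(3H)-one | O=C1C[C@H]2O[C@H](C(=O)c3ccccc3)C[C@H]2O1
F11 | step 4 | (3aS,5R,6aS)-5-[(R)-hydroxy(phenyl)methyl]tetrahydrofuro[3,2-b]furan-2(3H)-one | O=C1C[C@@H]2O[C@@H]([C@H](O)c3ccccc3)C[C@@H]2O1
F12 | step 9 | (3aR,5R,6aR)-2-oxohexahydrofuro[3,2-b]furan-5-carbonyl chloride | O=C1C[C@H]2O[C@@H](C(=O)Cl)C[C@H]2O1
F13 | step 9 | (3aR,5R,6aR)-5-benzoyltetrahydrofuro[3,2-b]furan-2(3H)-one (5-endo) | O=C1C[C@H]2O[C@@H](C(=O)c3ccccc3)C[C@H]2O1
F14 | step 11 | (R)-[(3aR,5S,6aR)-2-oxohexahydrofuro[3,2-b]furan-5-yl](phenyl)methyl methanesulfonate | O=C1C[C@H]2O[C@H]([C@H](OS(C)(=O)=O)c3ccccc3)C[C@H]2O1
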